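**Strategy**

Ring C is an α-ketol whose carbonyl C4 adjoins the fully substituted carbinol C3, while O1 sits on C8a, ortho to C4 on ring A. The route exploits both features by a [3+3] union at C3: an α-hydroxy ketone carrying the complete prenylated ring B supplies O1–C2–C3, and a 2-fluorobenzaldehyde supplies C4–C4a–C8a. In one flask the primary alkoxide displaces fluoride (O1–C8a) and a chiral triazolylidene carbene converts the aldehyde into an acyl anion equivalent that adds to the aryl ketone (C3–C4), closing ring C and setting the C3 stereocentre. The precursors are MOM-protected; methanolic acid removes the three MOM groups at the end.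

Key step: step 6

Assumption: 2',3'-dihydroxy-4'-methoxyacetophenone (1) and 2-fluoro-4-hydroxybenzaldehyde (7) are taken as commercial.
Assumption: step 6 is written for whichever antipode of the aminoindanol-derived triazolylidene opens the Re face of the ketone.

**Route**

Step 1
Reactants: 1 1-(2,3-dihydroxy-4-methoxyphenyl)ethan-1-one
Product: 2 1-[4-methoxy-2,3-bis(methoxymethoxy)phenyl]ethan-1-one
Conditions: NaH (2.2 equiv), MOMCl (2.4 equiv), DMF, 0 °C to rt
Reagents that add atoms: chloromethyl methyl ether (MOMCl), COCCl
Why: Williamson-type O-alkylation of the two sodium phenoxides, in which NaH in DMF also breaks the hydrogen bond of the 2-hydroxyl to the ketone, while the far less acidic methyl ketone is not deprotonated by the limited amount of base.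

Step 2
Reactants: 2 1-[4-methoxy-2,3-bis(methoxymethoxy)phenyl]ethan-1-one
Product: 3 1-[5-bromo-4-methoxy-2,3-bis(methoxymethoxy)phenyl]ethan-1-one
Conditions: NBS (1.0 equiv), MeCN, 0 °C to rt
Reagents that add atoms: N-bromosuccinimide (NBS), O=C1CCC(=O)N1Br
Why: Electrophilic aromatic bromination should go to C5, which is ortho to the 4-methoxy group, para to the 2-oxygen and meta to the acetyl group, whereas C6 is ortho to the deactivating acetyl group.

Step 3
Reactants: 3 1-[5-bromo-4-methoxy-2,3-bis(methoxymethoxy)phenyl]ethan-1-one
Product: 4 1-[4-methoxy-2,3-bis(methoxymethoxy)-5-(3-methylbut-2-en-1-yl)phenyl]ethan-1-one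
Conditions: tributyl(prenyl)stannane (1.3 equiv), Pd(PPh3)4 (5 mol%), DMF, 95 °C
Reagents that add atoms: tributyl(3-methylbut-2-en-1-yl)stannane, CCCC[Sn](CCCC)(CCCC)CC=C(C)C
Why: Stille cross-coupling (oxidative addition of the aryl bromide to zerovalent palladium, transmetalation, reductive elimination at the less substituted allyl terminus) is neutral, tolerates the ketone and the MOM acetals, and should give the linear prenyl arene.

Step 4
Reactants: 4 1-[4-methoxy-2,3-bis(methoxymethoxy)-5-(3-methylbut-2-en-1-yl)phenyl]ethan-1-one
Product: 6 2-hydroxy-1-[4-methoxy-2,3-bis(methoxymethoxy)-5-(3-methylbut-2-en-1-yl)phenyl]ethan-1-one, via hydroxy dimethyl ketal 5 (not isolated)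
Conditions: PhI(OAc)2 (1.2 equiv), KOH (3 equiv), MeOH, 0 °C to rt; then p-TsOH·H2O (cat.), acetone/H2O, rt
Reagents that add atoms: methanol, CO; water, O
Why: Moriarty α-hydroxylation, in which the potassium enolate is captured by the hypervalent iodine reagent, methoxide addition with loss of iodobenzene gives a methoxy epoxide that methanol opens to ketal 5, and catalytic acid then unmasks the ketone because the ketal is far more acid-labile than the aryl MOM acetals, the basic oxidation stage leaving the prenyl alkene alone.

Step 5
Reactants: 7 2-fluoro-4-hydroxybenzaldehyde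
Product: 8 2-fluoro-4-(methoxymethoxy)benzaldehyde
Conditions: MOMCl (1.3 equiv), K2CO3 (2 equiv), acetone, 0 °C to rt
Reagents that add atoms: chloromethyl methyl ether (MOMCl), COCCl
Why: Williamson-type O-alkylation of the acidic para-formyl phenoxide masks the only protic group of the electrophile, so that it cannot quench the alkoxide or deactivate the ring as a phenoxide in step 6.

Step 6
Reactants: 6 2-hydroxy-1-[4-methoxy-2,3-bis(methoxymethoxy)-5-(3-methylbut-2-en-1-yl)phenyl]ethan-1-one; 8 2-fluoro-4-(methoxymethoxy)benzaldehyde (1.1 equiv)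
Product: 10 (3S)-3-hydroxy-7-(methoxymethoxy)-3-[4-methoxy-2,3-bis(methoxymethoxy)-5-(3-methylbut-2-en-1-yl)phenyl]-2,3-dihydro-4H-chromen-4-one, via keto aldehyde 9 (not isolated)
Conditions: Cs2CO3 (1.5 equiv), cis-2-mesityl-5a,10b-dihydro-4H,6H-indeno[2,1-b][1,2,4]triazolo[4,3-d][1,4]oxazin-2-ium chloride (15 mol%, from cis-1-amino-2-indanol, in the antipode that leads to (3S)-10), 4 Å MS, DMSO, 25 °C, Ar, all components charged together
Reagents that add atoms: none
Why: Proposed new method: Cs2CO3 in DMSO turns the only free hydroxyl of 6 into a primary alkoxide that displaces fluoride from 8 by addition–elimination (SNAr) at the carbon ortho to the formyl group to give keto aldehyde 9; the triazolylidene carbene freed from the precatalyst by the same base adds to the aldehyde of 9, the resulting Breslow enaminol attacks the aryl ketone intramolecularly, and the tertiary alkoxide then expels the carbene to give 10. The closest known reaction types are the Cs2CO3-mediated SNAr of α-hydroxy ketones with fluoroarenes bearing an ortho acceptor and the carbene-catalysed enantioselective intramolecular crossed aldehyde–ketone benzoin reaction of 2-(2-oxoalkoxy)benzaldehydes to 3-hydroxychroman-4-ones; only their merger in one flask is new. Ring C closes in a 6-exo-trig mode with the carbinol oxygen exocyclic. The C3 stereocentre is under catalyst control: in the hydrogen-bonded transition state (enaminol O–H to ketone oxygen) the indane wall of the chosen carbene enantiomer is expected to leave the Re face of the ketone (O > CH2OAr > aryl) open, which gives the 3S configuration. The step needs the benzoin pathway to win over base-mediated aldol condensation of the OCH2 group onto the aldehyde (Rap–Stoermer benzofuran formation); the carbene is present from the start so that 9 is intercepted as it forms, neither carbonyl has another enolisable position, all phenols are masked as MOM ethers so that a single oxygen nucleophile exists, and the α-oxygen makes the ketone a reactive benzoin acceptor.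

Step 7
Reactants: 10 (3S)-3-hydroxy-7-(methoxymethoxy)-3-[4-methoxy-2,3-bis(methoxymethoxy)-5-(3-methylbut-2-en-1-yl)phenyl]-2,3-dihydro-4H-chromen-4-one
Product: 11 (3S)-3-[2,3-dihydroxy-4-methoxy-5-(3-methylbut-2-en-1-yl)phenyl]-3,7-dihydroxy-2,3-dihydro-4H-chromen-4-one
Conditions: HCl (ca. 1.5 M, from AcCl in MeOH), MeOH/THF, 0 °C to rt
Reagents that add atoms: none
Why: Acid-catalysed acetal exchange (methanolysis) should remove the three aryl MOM groups under conditions mild enough that the tertiary carbinol, whose ionisation is disfavoured by the adjacent C4 carbonyl, keeps its configuration and the prenyl group, which has no ortho hydroxyl to cyclise onto, stays intact.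

**Compound list**

1 | 1-(2,3-dihydroxy-4-methoxyphenyl)ethan-1-one | CC(=O)c1ccc(OC)c(O)c1O | starting material
2 | 1-[4-methoxy-2,3-bis(methoxymethoxy)phenyl]ethan-1-one | CC(=O)c1ccc(OC)c(OCOC)c1OCOC | intermediate
3 | 1-[5-bromo-4-methoxy-2,3-bis(methoxymethoxy)phenyl]ethan-1-one | CC(=O)c1cc(Br)c(OC)c(OCOC)c1OCOC | intermediate
4 | 1-[4-methoxy-2,3-bis(methoxymethoxy)-5-(3-methylbut-2-en-1-yl)phenyl]ethan-1-one | CC(=O)c1cc(CC=C(C)C)c(OC)c(OCOC)c1OCOC | intermediate
5 | 2,2-dimethoxy-2-[4-methoxy-2,3-bis(methoxymethoxy)-5-(3-methylbut-2-en-1-yl)phenyl]ethan-1-ol (not isolated) | COC(OC)(CO)c1cc(CC=C(C)C)c(OC)c(OCOC)c1OCOC | intermediate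
6 | 2-hydroxy-1-[4-methoxy-2,3-bis(methoxymethoxy)-5-(3-methylbut-2-en-1-yl)phenyl]ethan-1-one | O=C(CO)c1cc(CC=C(C)C)c(OC)c(OCOC)c1OCOC | intermediate
7 | 2-fluoro-4-hydroxybenzaldehyde | O=Cc1ccc(O)cc1F | starting material
8 | 2-fluoro-4-(methoxymethoxy)benzaldehyde | O=Cc1ccc(OCOC)cc1F | intermediate
9 | 4-(methoxymethoxy)-2-{2-[4-methoxy-2,3-bis(methoxymethoxy)-5-(3-methylbut-2-en-1-yl)phenyl]-2-oxoethoxy}benzaldehyde (not isolated) | O=Cc1ccc(OCOC)cc1OCC(=O)c1cc(CC=C(C)C)c(OC)c(OCOC)c1OCOC | intermediate
10 | (3S)-3-hydroxy-7-(methoxymethoxy)-3-[4-methoxy-2,3-bis(methoxymethoxy)-5-(3-methylbut-2-en-1-yl)phenyl]-2,3-dihydro-4H-chromen-4-one | COc1c(CC=C(C)C)cc([C@]2(O)COc3cc(OCOC)ccc3C2=O)c(OCOC)c1OCOC | intermediate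
11 | (3S)-3-[2,3-dihydroxy-4-methoxy-5-(3-methylbut-2-en-1-yl)phenyl]-3,7-dihydroxy-2,3-dihydro-4H-chromen-4-one | COc1c(CC=C(C)C)cc([C@]2(O)COc3cc(O)ccc3C2=O)c(O)c1O | target

**Count and risks**

Total step count: 7. Longest linear sequence: 6 steps (steps 1, 2, 3, 4, 6, 7).

Steps most likely to fail:

1. Step 6 (proposed new method). The domino may be diverted by aldol condensation of the intermediate onto its own aldehyde, stalled by slow fluoride displacement at the alkoxy-substituted ring, or compromised by poor facial selectivity in the polar medium. The fallback separates the two bond formations and uses known chemistry only; it sets out from 5 (taken from step 4 before the acid stage) and 8 and comes back at 10. The alkoxide of 5 (NaH, DMF, 0 °C to rt) is arylated with 8 by SNAr to give 2-{2,2-dimethoxy-2-[4-methoxy-2,3-bis(methoxymethoxy)-5-(3-methylbut-2-en-1-yl)phenyl]ethoxy}-4-(methoxymethoxy)benzaldehyde F1; the ketal has no enolisable position, so no aldol pathway exists at this stage. Catalytic p-TsOH in wet acetone then releases keto aldehyde 9, which is isolated and cyclised with the same triazolium salt and Et3N or DBU in toluene/THF at rt to 10. One calibration run settles which antipode of the precatalyst is used.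

2. Step 3. The allyl unit may be transferred through its γ-carbon to give the reverse-prenyl isomer, and oxidative addition to the electron-rich bromide may be slow. The fallback sets out from 3 and comes back at 4. Stille coupling with allyltributylstannane (C=CC[Sn](CCCC)(CCCC)CCCC), for which the regiochemistry is immaterial, should give 1-[4-methoxy-2,3-bis(methoxymethoxy)-5-(prop-2-en-1-yl)phenyl]ethan-1-one F2. Cross-metathesis of F2 with excess 2-methylbut-2-ene (CC=C(C)C) and the second-generation Grubbs catalyst RuCl2(=CHPh)(PCy3)(H2IMes) in CH2Cl2 at 40 °C then gives 4.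

3. Step 4. The iodine oxidant may attack the trisubstituted alkene or over-oxidise the side chain, and the MOM group ortho to the ketone may be lost during ketal hydrolysis. The fallback changes the order so that the oxidant never meets the alkene; it sets out from 3 and comes back at 6 by way of 5. The same PhI(OAc)2/KOH/MeOH treatment of 3 gives 2-[5-bromo-4-methoxy-2,3-bis(methoxymethoxy)phenyl]-2,2-dimethoxyethan-1-ol F3. Stille prenylation of F3 (stannane and Pd(PPh3)4 as in step 3) gives 5, and hydrolysis with PPTS in wet acetone, a buffered acid, gives 6.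

Further compounds
F1 | step 6 | 2-{2,2-dimethoxy-2-[4-methoxy-2,3-bis(methoxymethoxy)-5-(3-methylbut-2-en-1-yl)phenyl]ethoxy}-4-(methoxymethoxy)benzaldehyde | COC(OC)(COc1cc(OCOC)ccc1C=O)c1cc(CC=C(C)C)c(OC)c(OCOC)c1OCOC
F2 | step 3 | 1-[4-methoxy-2,3-bis(methoxymethoxy)-5-(prop-2-en-1-yl)phenyl]ethan-1-one | CC(=O)c1cc(CC=C)c(OC)c(OCOC)c1OCOC
F3 | step 4 | 2-[5-bromo-4-methoxy-2,3-bis(methoxymethoxy)phenyl]-2,2-dimethoxyethan-1-ol | COC(OC)(CO)c1cc(Br)c(OC)c(OCOC)c1OCOC
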